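All runs are simulated with constants of no real substance; noise was put on by code.

The trap is to run the rise of intermediate D forward to 25 min. In the noon run it climbs from 41% at 6.00 min to 49% at 10.0 min, then more slowly to 51% at 12.0 min. I therefore ask where it stops, not how fast it moves.

| setting | spring | noon | theta | delta |
|---|---|---|---|---|
| substrate | 0.050 M | 0.050 M | 0.050 M | 0.050 M |
| coupling partner | 0.071 M | 0.17 M | 0.100 M | 0.250 M |
| remark | run made earlier | run made earlier |  |  |
| time |  |  | 25 min | 25 min |

| run | time / min | intermediate D / % | intermediate A / % | target / % | intermediate B / % | substrate / % |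
|---|---|---|---|---|---|---|
| spring | 1.50 | 4 | 47 | 1 | 27 | 17 |
| spring | 4.00 | 7 | 51 | 3 | 32 | 2 |
| spring | 8.00 | 16 | 50 | 3 | 31 | 0 |
| spring | 12.0 | 11 | 47 | 0 | 29 | 1 |
| noon | 3.00 | 26 | 44 | 2 | 26 | 0 |
| noon | 6.00 | 41 | 35 | 0 | 20 | 0 |
| noon | 10.0 | 49 | 28 | 1 | 19 | 2 |
| noon | 12.0 | 51 | 29 | 1 | 18 | 0 |

(readings scatter by 1.5 percentage points)

- which of these there is most of at the end, counted by the substrate in it, theta (intermediate D / intermediate B / target / intermediate A)
- which of these there is most of at the end, counted by the substrate in it, delta (intermediate D / intermediate B / target / intermediate A)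
- the largest of these amounts at the end, in percent of the substrate charged, theta
- the largest of these amounts at the end, in percent of the substrate charged, delta

- a reading or a percentage of target counts all its forms, free or not

I take the run in slow motion. In the first minutes of the spring run, substrate, the limiting reagent, falls to 2% by 4.00 min, while intermediates A and B appear together. I assume this costs one equivalent of coupling partner. In the middle of the noon run, intermediate D grows as A and B fall, and at 12.0 min A stands to B as 1.61. At that end the three hold 98.0% of the substrate, and target reads 1%, with a scatter of 1.5 percentage points.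

So, setting target aside at that reading, I write an approximate substrate balance and carry one quantity, the pairing quotient K′: intermediate D over the pool of A and B, per molar of free coupling partner.

[intermediate A] + [intermediate B] + [intermediate D] ≈ [substrate] charged

[coupling partner] free ≈ [coupling partner] charged − [substrate] charged − [intermediate D]

[intermediate D] = K′ ([intermediate A] + [intermediate B]) [coupling partner] free

The last noon reading gives K′ = 11.5 M⁻¹. The last spring reading gives 9.34 M⁻¹, on a reckoned free partner of 0.0155 M.

Solving the three lines, my theta has intermediate D at 29.0% and intermediate A at 43.8%. My delta has intermediate D at 65.7%.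

The forecast names intermediate A at 44% for theta and intermediate D at 65% for delta, on the ground that “The plateaus fit an equilibrium”. It picks the same species as I do, and its delta figure differs slightly from mine.

The flasks give intermediate A at 40.5% in theta and intermediate D at 68.8% in delta.

    substrate + coupling partner → intermediate A (k = 0.460 M⁻¹ s⁻¹)
    intermediate A ⇌ intermediate B (K = 0.620, k = 0.0550 s⁻¹)
    substrate ⇌ intermediate C (K = 2.60, k = 0.00170 s⁻¹)
    coupling partner + intermediate B ⇌ intermediate D (K = 36.0 M⁻¹, k = 0.0570 M⁻¹ s⁻¹)
    intermediate C ⇌ target (K = 21.0, k = 8.30 × 10⁻⁴ s⁻¹)
    coupling partner + target ⇌ idle adduct, settled at all times (K = 15.0 M⁻¹)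

Delta holds 68.8% of intermediate D at 25 min and 68.9% at 250 min, so its amount stands still over that stretch, 3.1 points above my reckoning. The neighbouring flask is delta with 0.12 M of substrate, which makes 2.08 equiv of coupling partner. The same three lines with the same K′ give it 46.1% of intermediate D. That flask gives 49.1%, with 29% of its coupling partner still unbound.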